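A direct plan would copy the presumed biogenesis. 5-Hydroxyconiferaldehyde A1 would be dimerised with a silver salt such as Ag2CO3 to the racemic trans dialdehyde A2. The saturated formyl group of A2 would be reduced with NaBH4 to the racemic alcohol A3, and A3 would be resolved with a lipase. Its weakest points would be:
- The oxidative phenol coupling: a free catechol radical can pair at several positions and polymerise, so which ring oxygen bonds to which carbon, and the trans arrangement, would rest on the substrate alone.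
- The reduction of one aldehyde beside an enal, run on a crude dialdehyde whose formyl-bearing centre can epimerise.
- The final kinetic resolution, which would set the absolute configuration only by discarding at least half of the most advanced material.

**Plan of the new route** (benzodioxine locants: O1, C2, C3, O4, C4a, C5 to C8, C8a; ring A = benzo ring, ring B = dioxane, ring C = pendant aryl)
- Cuts, in retrosynthetic order: the aryl–oxygen bond O4–C4a of ring B, then the C2–C3 bond between the two stereocentres, then O1–CH2 of an aryloxyacetyl imide. The enal is traced back to a nitrile on ring A.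
- Enabling feature: C2 carries the aryloxy oxygen O1 and a hydroxymethyl carbon (a reduced carboxyl), and C3 is an aryl carbinol carbon. O1–C2(CH2OH)–C3(O4)–ring C is therefore the retron of an aryloxyacetate (glycolate) aldol.
- Regiochemistry: O1 sits on the ring A carbon C8a, between the methoxy carbon C8 and C4a. The phenol 3-bromo-4-hydroxy-5-methoxybenzonitrile therefore fixes which oxygen goes where.
- Ring order: rings A and C are bought. Both stereocentres are set on an open chain by the aldol. Ring B closes afterwards from its aryl side with retention, so the syn (threo) chain becomes the trans ring.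
- The weak steps do not arise: there is no radical coupling, only one aldehyde is ever present at a time, and the absolute configuration comes from the auxiliary, not from a resolution.

Key step: step 3

Remark: compounds 3 and 4 are taken as catalogue compounds (3 is otherwise one step from 5-bromovanillin, 4 one step from (4S)-4-benzyl-1,3-oxazolidin-2-one).

**Step 1**
Reactants: 1 3,4-dihydroxy-5-methoxybenzaldehyde
Product: 2 3-methoxy-4,5-bis(methoxymethoxy)benzaldehyde
Conditions: MOMCl (3 equiv), iPr2NEt (4 equiv), CH2Cl2, 0 °C to rt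
Reagents that add atoms: chloromethyl methyl ether, COCCl
Why: O-alkylation of both phenols with the reactive alpha-chloro ether (Williamson-type etherification) masks the catechol of ring C as base-stable, acid-labile acetals; no stereocentre is involved.

**Step 2**
Reactants: 3 3-bromo-4-hydroxy-5-methoxybenzonitrile; 4 (4S)-4-benzyl-3-(chloroacetyl)-1,3-oxazolidin-2-one
Product: 5 (4S)-4-benzyl-3-[(2-bromo-4-cyano-6-methoxyphenoxy)acetyl]-1,3-oxazolidin-2-one
Conditions: K2CO3 (1.5 equiv), DMF, rt to 40 °C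
Reagents that add atoms: none
Why: Williamson ether synthesis, in which the acidic para-cyano phenoxide displaces chloride from the alpha-chloro imide faster than it attacks an acyl carbon; this makes the O1–CH2 bond at a carbon that is not yet stereogenic and places O1 between the methoxy and the bromo carbons of ring A.

**Step 3**
Reactants: 5 (4S)-4-benzyl-3-[(2-bromo-4-cyano-6-methoxyphenoxy)acetyl]-1,3-oxazolidin-2-one; 2 3-methoxy-4,5-bis(methoxymethoxy)benzaldehyde
Product: 7 (4S)-4-benzyl-3-{(2S,3R)-2-(2-bromo-4-cyano-6-methoxyphenoxy)-3-hydroxy-3-[3-methoxy-4,5-bis(methoxymethoxy)phenyl]propanoyl}-1,3-oxazolidin-2-one, via dibutylboron (Z)-enolate 6 (not isolated)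
Conditions: Bu2BOTf (1.3 equiv), iPr2NEt (1.5 equiv), CH2Cl2, −78 to 0 °C; 2 (1.2 equiv), −78 to 0 °C; pH 7 phosphate buffer, MeOH, 30% H2O2, 0 °C
Reagents that add atoms: none
Why: Soft enolisation of imide 5 by Bu2BOTf and the amine should give the (Z)-boron enolate 6, which adds to aldehyde 2 through a closed, six-membered Zimmerman–Traxler chair; the closest known reaction type is the Evans syn aldol of alkoxy- and aryloxyacetyl oxazolidinones (glycolate aldol). The step closes no ring but forms the C2–C3 bond of the future ring B and joins the ring A and ring C halves. The syn (threo) relation of C2 and C3 follows from the Z enolate with the aryl group of 2 equatorial in the chair. The absolute sense follows from the benzyl group of the (4S) auxiliary, which, in the dipole-opposed, non-chelated arrangement enforced by boron, blocks one enolate face, so that the (2S,3R) adduct is expected; this is the arrangement that becomes (2R,3R) in the target, the descriptor at C2 changing only because the carbonyl is later reduced. The step needs a single enolate geometry and a single electrophile: the short B–O bonds and the lack of a free coordination site on boron secure the former, and keeping the ring A side chain as a nitrile (not an aldehyde) secures the latter. The aryl bromide, the nitrile and the methoxymethyl ethers are inert under these conditions.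

**Step 4**
Reactants: 7 (4S)-4-benzyl-3-{(2S,3R)-2-(2-bromo-4-cyano-6-methoxyphenoxy)-3-hydroxy-3-[3-methoxy-4,5-bis(methoxymethoxy)phenyl]propanoyl}-1,3-oxazolidin-2-one
Product: 8 3-bromo-4-{[(1R,2R)-1,3-dihydroxy-1-[3-methoxy-4,5-bis(methoxymethoxy)phenyl]propan-2-yl]oxy}-5-methoxybenzonitrile
Conditions: LiBH4 (2 equiv), MeOH (2 equiv), THF, 0 °C
Reagents that add atoms: none
Why: Reductive removal of the Evans auxiliary by hydride attack on the exocyclic imide carbonyl should give the primary alcohol without reducing the aryl nitrile or bromide and without epimerising the aryloxy-bearing carbon, which is no longer alpha to a carbonyl afterwards.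

**Step 5**
Reactants: 8 3-bromo-4-{[(1R,2R)-1,3-dihydroxy-1-[3-methoxy-4,5-bis(methoxymethoxy)phenyl]propan-2-yl]oxy}-5-methoxybenzonitrile
Product: 9 3-bromo-4-{[(1R,2R)-1-hydroxy-1-[3-methoxy-4,5-bis(methoxymethoxy)phenyl]-3-(triphenylmethoxy)propan-2-yl]oxy}-5-methoxybenzonitrile
Conditions: TrCl (1.2 equiv), Et3N, DMAP (cat.), CH2Cl2, rt
Reagents that add atoms: trityl chloride, ClC(c1ccccc1)(c2ccccc2)c3ccccc3
Why: Tritylation is selective for the primary over the hindered secondary benzylic hydroxyl; the primary oxygen must be masked because it could also close a six-membered ring onto the bromo carbon, and a trityl group, unlike a silyl group, cannot migrate to the benzylic oxygen under base.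

**Step 6**
Reactants: 9 3-bromo-4-{[(1R,2R)-1-hydroxy-1-[3-methoxy-4,5-bis(methoxymethoxy)phenyl]-3-(triphenylmethoxy)propan-2-yl]oxy}-5-methoxybenzonitrile
Product: 10 (2R,3R)-8-methoxy-3-[3-methoxy-4,5-bis(methoxymethoxy)phenyl]-2-[(triphenylmethoxy)methyl]-2,3-dihydro-1,4-benzodioxine-6-carbonitrile
Conditions: Pd(OAc)2 (3 mol %), 2-(di-tert-butylphosphino)-1,1'-binaphthyl (4 mol %), Cs2CO3 (1.5 equiv), toluene, 70 °C, Ar
Reagents that add atoms: none
Why: Palladium-catalysed intramolecular C–O coupling (Buchwald–Hartwig etherification), in which oxidative addition of the C–Br bond to zerovalent palladium, alkoxide binding and C–O reductive elimination from divalent palladium close ring B at O4–C4a; the carbinol C–O bond is never broken, so C3 keeps its configuration and the threo chain should become the trans (2R,3R) ring, the bulky electron-rich phosphine favouring reductive elimination over beta-hydride elimination.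

**Step 7**
Reactants: 10 (2R,3R)-8-methoxy-3-[3-methoxy-4,5-bis(methoxymethoxy)phenyl]-2-[(triphenylmethoxy)methyl]-2,3-dihydro-1,4-benzodioxine-6-carbonitrile
Product: 12 (2R,3R)-8-methoxy-3-[3-methoxy-4,5-bis(methoxymethoxy)phenyl]-2-[(triphenylmethoxy)methyl]-2,3-dihydro-1,4-benzodioxine-6-carbaldehyde, via aldimine 11 (not isolated)
Conditions: iBu2AlH (1.5 equiv), CH2Cl2, −78 °C; then aq. KNaC4H4O6 (potassium sodium tartrate), rt
Reagents that add atoms: water, O
Why: Partial reduction of the aryl nitrile by iBu2AlH stops at the N-aluminated aldimine, which should hydrolyse on neutral aqueous work-up to the aldehyde; the ethers, the trityl group and both stereocentres are not touched.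

**Step 8**
Reactants: 12 (2R,3R)-8-methoxy-3-[3-methoxy-4,5-bis(methoxymethoxy)phenyl]-2-[(triphenylmethoxy)methyl]-2,3-dihydro-1,4-benzodioxine-6-carbaldehyde; 13 (1,3-dioxolan-2-ylmethyl)triphenylphosphonium bromide
Product: 15 (E)-3-[(2R,3R)-3-(3,4-dihydroxy-5-methoxyphenyl)-2-(hydroxymethyl)-8-methoxy-2,3-dihydro-1,4-benzodioxin-6-yl]prop-2-enal, via vinyl dioxolane 14 (not isolated)
Conditions: 13 (1.6 equiv), KOtBu (1.6 equiv), THF, 0 to 50 °C, Ar; then 3 M aq. HCl/THF 1:1, 45 °C
Reagents that add atoms: water, O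
Why: Wittig olefination with the acetal-masked formylmethylene ylide should give vinyl dioxolane 14 without double homologation, and one aqueous acid treatment should then hydrolyse the acetal (the E/Z mixture converging on the conjugated E-enal), both methoxymethyl ethers and the trityl ether; neither stereocentre is alpha to a carbonyl and the trans ring is the more stable arrangement.

**Compound list**
1 | 3,4-dihydroxy-5-methoxybenzaldehyde | COc1cc(C=O)cc(O)c1O | starting material
2 | 3-methoxy-4,5-bis(methoxymethoxy)benzaldehyde | COCOc1cc(C=O)cc(OC)c1OCOC | intermediate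
3 | 3-bromo-4-hydroxy-5-methoxybenzonitrile | COc1cc(C#N)cc(Br)c1O | starting material
4 | (4S)-4-benzyl-3-(chloroacetyl)-1,3-oxazolidin-2-one | O=C1OC[C@H](Cc2ccccc2)N1C(=O)CCl | starting material
5 | (4S)-4-benzyl-3-[(2-bromo-4-cyano-6-methoxyphenoxy)acetyl]-1,3-oxazolidin-2-one | O=C1OC[C@H](Cc2ccccc2)N1C(=O)COc3c(Br)cc(C#N)cc3OC | intermediate
6 | (4S)-4-benzyl-3-[(Z)-2-(2-bromo-4-cyano-6-methoxyphenoxy)-1-[(dibutylboranyl)oxy]ethenyl]-1,3-oxazolidin-2-one (dibutylboron (Z)-enolate) | O=C1OC[C@H](Cc2ccccc2)N1/C(OB(CCCC)CCCC)=C/Oc3c(Br)cc(C#N)cc3OC | intermediate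
7 | (4S)-4-benzyl-3-{(2S,3R)-2-(2-bromo-4-cyano-6-methoxyphenoxy)-3-hydroxy-3-[3-methoxy-4,5-bis(methoxymethoxy)phenyl]propanoyl}-1,3-oxazolidin-2-one | O=C1OC[C@H](Cc2ccccc2)N1C(=O)[C@@H](Oc3c(Br)cc(C#N)cc3OC)[C@H](O)c4cc(OC)c(OCOC)c(OCOC)c4 | intermediate
8 | 3-bromo-4-{[(1R,2R)-1,3-dihydroxy-1-[3-methoxy-4,5-bis(methoxymethoxy)phenyl]propan-2-yl]oxy}-5-methoxybenzonitrile | OC[C@@H](Oc1c(Br)cc(C#N)cc1OC)[C@H](O)c2cc(OC)c(OCOC)c(OCOC)c2 | intermediate
9 | 3-bromo-4-{[(1R,2R)-1-hydroxy-1-[3-methoxy-4,5-bis(methoxymethoxy)phenyl]-3-(triphenylmethoxy)propan-2-yl]oxy}-5-methoxybenzonitrile | C(c1ccccc1)(c2ccccc2)(c3ccccc3)OC[C@@H](Oc4c(Br)cc(C#N)cc4OC)[C@H](O)c5cc(OC)c(OCOC)c(OCOC)c5 | intermediate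
10 | (2R,3R)-8-methoxy-3-[3-methoxy-4,5-bis(methoxymethoxy)phenyl]-2-[(triphenylmethoxy)methyl]-2,3-dihydro-1,4-benzodioxine-6-carbonitrile | C(c1ccccc1)(c2ccccc2)(c3ccccc3)OC[C@H]4Oc5c(OC)cc(C#N)cc5O[C@@H]4c6cc(OC)c(OCOC)c(OCOC)c6 | intermediate
11 | 1-{(2R,3R)-8-methoxy-3-[3-methoxy-4,5-bis(methoxymethoxy)phenyl]-2-[(triphenylmethoxy)methyl]-2,3-dihydro-1,4-benzodioxin-6-yl}methanimine (aldimine) | C(c1ccccc1)(c2ccccc2)(c3ccccc3)OC[C@H]4Oc5c(OC)cc(C=N)cc5O[C@@H]4c6cc(OC)c(OCOC)c(OCOC)c6 | intermediate
12 | (2R,3R)-8-methoxy-3-[3-methoxy-4,5-bis(methoxymethoxy)phenyl]-2-[(triphenylmethoxy)methyl]-2,3-dihydro-1,4-benzodioxine-6-carbaldehyde | C(c1ccccc1)(c2ccccc2)(c3ccccc3)OC[C@H]4Oc5c(OC)cc(C=O)cc5O[C@@H]4c6cc(OC)c(OCOC)c(OCOC)c6 | intermediate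
13 | (1,3-dioxolan-2-ylmethyl)triphenylphosphonium bromide | [Br-].C(C1OCCO1)[P+](c2ccccc2)(c3ccccc3)c4ccccc4 | starting material
14 | (2R,3R)-6-[2-(1,3-dioxolan-2-yl)ethenyl]-8-methoxy-3-[3-methoxy-4,5-bis(methoxymethoxy)phenyl]-2-[(triphenylmethoxy)methyl]-2,3-dihydro-1,4-benzodioxine (E/Z mixture, geometry not defined) | C(c1ccccc1)(c2ccccc2)(c3ccccc3)OC[C@H]4Oc5c(OC)cc(C=CC7OCCO7)cc5O[C@@H]4c6cc(OC)c(OCOC)c(OCOC)c6 | intermediate
15 | (E)-3-[(2R,3R)-3-(3,4-dihydroxy-5-methoxyphenyl)-2-(hydroxymethyl)-8-methoxy-2,3-dihydro-1,4-benzodioxin-6-yl]prop-2-enal | COc1cc([C@H]2Oc3cc(/C=C/C=O)cc(OC)c3O[C@@H]2CO)cc(O)c1O | target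

**Step count:** 8 steps in total; the longest linear sequence is 7 steps (steps 2 to 8, from 3 and 4); step 1 is a one-step side branch.

**Steps most likely to fail**

1. Step 3 (aldol).
   - What may go wrong: incomplete enolisation or eroded facial and syn selectivity with the bulky, electron-poor aryloxy enolate, or retro-aldol cleavage on work-up.
   - Fallback, setting out from 3 and 2 and coming back at 8: the stereocentres would be set by reduction instead of by C–C bond formation.
   - Phenol 3 would be alkylated with ethyl bromoacetate (K2CO3, acetone) to ethyl (2-bromo-4-cyano-6-methoxyphenoxy)acetate F1.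
   - Its lithium enolate (LiN(iPr)2, THF, −78 °C) would add to aldehyde 2 without stereocontrol to give ethyl 2-(2-bromo-4-cyano-6-methoxyphenoxy)-3-hydroxy-3-[3-methoxy-4,5-bis(methoxymethoxy)phenyl]propanoate F2 as a mixture of isomers.
   - Dess–Martin oxidation would give the configurationally labile keto ester ethyl 2-(2-bromo-4-cyano-6-methoxyphenoxy)-3-[3-methoxy-4,5-bis(methoxymethoxy)phenyl]-3-oxopropanoate F3.
   - Asymmetric transfer hydrogenation under dynamic kinetic resolution (RuCl(p-cymene)[(S,S)-TsDPEN], HCO2H/Et3N 5:2, rt) should funnel F3 to ethyl (2S,3R)-2-(2-bromo-4-cyano-6-methoxyphenoxy)-3-hydroxy-3-[3-methoxy-4,5-bis(methoxymethoxy)phenyl]propanoate F4. The catalyst enantiomer is chosen by the usual aryl ketone model.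
   - LiBH4 in THF would reduce F4 to diol 8.

2. Step 6 (ring closure).
   - What may go wrong: beta-hydride elimination from the palladium alkoxide of the secondary benzylic alcohol (ketone plus hydrodebrominated arene), or slow C–O reductive elimination.
   - Fallback, setting out from 8 and coming back at 10: ring B would be closed at the benzylic carbon instead of at the aryl carbon.
   - Miyaura borylation of 8 (B2pin2, PdCl2(dppf), KOAc, dioxane, 80 °C) would give 4-{[(1R,2R)-1,3-dihydroxy-1-[3-methoxy-4,5-bis(methoxymethoxy)phenyl]propan-2-yl]oxy}-3-methoxy-5-(4,4,5,5-tetramethyl-1,3,2-dioxaborolan-2-yl)benzonitrile F5.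
   - Oxidation (aq. H2O2, NaHCO3, THF, 0 °C) would give the phenol 4-{[(1R,2R)-1,3-dihydroxy-1-[3-methoxy-4,5-bis(methoxymethoxy)phenyl]propan-2-yl]oxy}-3-hydroxy-5-methoxybenzonitrile F6.
   - Catalytic TsOH in CH2Cl2 at rt would ionise the para-alkoxybenzylic alcohol, and the phenol would close the ring at C3. With C2 fixed, the diequatorial trans isomer is expected to prevail, and any cis isomer would have to be separated. The product would be (2R,3R)-2-(hydroxymethyl)-8-methoxy-3-[3-methoxy-4,5-bis(methoxymethoxy)phenyl]-2,3-dihydro-1,4-benzodioxine-6-carbonitrile F7.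
   - Tritylation of F7 as in step 5 would give 10.

3. Step 8 (homologation and global deprotection).
   - What may go wrong: incomplete Z-to-E convergence of the enal, or loss of material in acid while the enal is present (reaction of the liberated formaldehyde with the electron-rich catechol ring, or opening of the benzylic C3–O4 bond).
   - Fallback, setting out from 10 and coming back at 15: the protecting groups would be removed before any enal exists, and the enal would be made last under neutral conditions.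
   - 3 M aq. HCl/THF at 45 °C on nitrile 10 would give (2R,3R)-3-(3,4-dihydroxy-5-methoxyphenyl)-2-(hydroxymethyl)-8-methoxy-2,3-dihydro-1,4-benzodioxine-6-carbonitrile F8.
   - Excess iBu2AlH (THF/CH2Cl2, −78 to −20 °C, then aqueous potassium sodium tartrate) would give (2R,3R)-3-(3,4-dihydroxy-5-methoxyphenyl)-2-(hydroxymethyl)-8-methoxy-2,3-dihydro-1,4-benzodioxine-6-carbaldehyde F9.
   - Wittig reaction of F9 with the stabilised ylide Ph3P=CHCHO (toluene/THF, 70 °C) should give the E-enal 15 directly.

**Further compounds**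
F1 | step 3 | ethyl (2-bromo-4-cyano-6-methoxyphenoxy)acetate | CCOC(=O)COc1c(Br)cc(C#N)cc1OC
F2 | step 3 | ethyl 2-(2-bromo-4-cyano-6-methoxyphenoxy)-3-hydroxy-3-[3-methoxy-4,5-bis(methoxymethoxy)phenyl]propanoate (mixture of stereoisomers) | CCOC(=O)C(Oc1c(Br)cc(C#N)cc1OC)C(O)c2cc(OC)c(OCOC)c(OCOC)c2
F3 | step 3 | ethyl 2-(2-bromo-4-cyano-6-methoxyphenoxy)-3-[3-methoxy-4,5-bis(methoxymethoxy)phenyl]-3-oxopropanoate (racemic) | CCOC(=O)C(Oc1c(Br)cc(C#N)cc1OC)C(=O)c2cc(OC)c(OCOC)c(OCOC)c2
F4 | step 3 | ethyl (2S,3R)-2-(2-bromo-4-cyano-6-methoxyphenoxy)-3-hydroxy-3-[3-methoxy-4,5-bis(methoxymethoxy)phenyl]propanoate | CCOC(=O)[C@@H](Oc1c(Br)cc(C#N)cc1OC)[C@H](O)c2cc(OC)c(OCOC)c(OCOC)c2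
F5 | step 6 | 4-{[(1R,2R)-1,3-dihydroxy-1-[3-methoxy-4,5-bis(methoxymethoxy)phenyl]propan-2-yl]oxy}-3-methoxy-5-(4,4,5,5-tetramethyl-1,3,2-dioxaborolan-2-yl)benzonitrile | OC[C@@H](Oc1c(B2OC(C)(C)C(C)(C)O2)cc(C#N)cc1OC)[C@H](O)c3cc(OC)c(OCOC)c(OCOC)c3
F6 | step 6 | 4-{[(1R,2R)-1,3-dihydroxy-1-[3-methoxy-4,5-bis(methoxymethoxy)phenyl]propan-2-yl]oxy}-3-hydroxy-5-methoxybenzonitrile | OC[C@@H](Oc1c(O)cc(C#N)cc1OC)[C@H](O)c3cc(OC)c(OCOC)c(OCOC)c3
F7 | step 6 | (2R,3R)-2-(hydroxymethyl)-8-methoxy-3-[3-methoxy-4,5-bis(methoxymethoxy)phenyl]-2,3-dihydro-1,4-benzodioxine-6-carbonitrile | OC[C@H]1Oc2c(OC)cc(C#N)cc2O[C@@H]1c3cc(OC)c(OCOC)c(OCOC)c3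
F8 | step 8 | (2R,3R)-3-(3,4-dihydroxy-5-methoxyphenyl)-2-(hydroxymethyl)-8-methoxy-2,3-dihydro-1,4-benzodioxine-6-carbonitrile | OC[C@H]1Oc2c(OC)cc(C#N)cc2O[C@@H]1c3cc(OC)c(O)c(O)c3
F9 | step 8 | (2R,3R)-3-(3,4-dihydroxy-5-methoxyphenyl)-2-(hydroxymethyl)-8-methoxy-2,3-dihydro-1,4-benzodioxine-6-carbaldehyde | OC[C@H]1Oc2c(OC)cc(C=O)cc2O[C@@H]1c3cc(OC)c(O)c(O)c3
A1 | direct plan | (E)-3-(3,4-dihydroxy-5-methoxyphenyl)prop-2-enal | COc1cc(/C=C/C=O)cc(O)c1O
A2 | direct plan | racemic trans-3-(3,4-dihydroxy-5-methoxyphenyl)-8-methoxy-6-[(E)-3-oxoprop-1-enyl]-2,3-dihydro-1,4-benzodioxine-2-carbaldehyde (one enantiomer drawn) | COc1cc([C@H]2Oc3cc(/C=C/C=O)cc(OC)c3O[C@@H]2C=O)cc(O)c1O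
A3 | direct plan | racemic trans-(E)-3-[3-(3,4-dihydroxy-5-methoxyphenyl)-2-(hydroxymethyl)-8-methoxy-2,3-dihydro-1,4-benzodioxin-6-yl]prop-2-enal (one enantiomer drawn) | COc1cc([C@H]2Oc3cc(/C=C/C=O)cc(OC)c3O[C@@H]2CO)cc(O)c1O
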